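**Retrosynthetic overview**

1. Ustusoic acid B is traced back to a 6β,9α-dihydroxy-12-oxo C11 tert-butyl ester (late acylation of the axial 6β-OH, then ester acidolysis). Its 6β-OH and C12 aldehyde come from a 6-oxo-12-methyl ester by α-face hydride reduction and re-oxidation at C12; the 9α-OH comes from α-oxygenation of a drim-8-ene diester dienolate.
2. Ring B is the only ring made (ring A arrives intact from β-cyclocitral). It is closed last, at C6–C7, by an intramolecular vinylogous aldol addition of a monocyclic seco-aldehyde.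
3. Enabling feature: C7–C8(–C12)–C9–C11 is an itaconate unit, so C7 is the γ-carbon of the C11 ester through C8/C9 and becomes nucleophilic toward a C6 aldehyde on ring A. The C8=C9 alkene formed in ring B is then used in reverse (C7 deprotonation, C9 oxygenation) to place 9α-OH and the C7=C8 bond.
4. The seco-aldehyde comes from methyl β-cyclogeranyl itaconate by an enantioselective Ireland–Claisen rearrangement (C9–C10 bond; quaternary C10 is the only stereocentre set by a reagent) and a face-selective hydroboration (C5). C6 and C9 are relayed from these centres.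

Key step: step 8

**Remarks on the chemistry (assumptions)**

- Locants are those of the drimane skeleton (ring A: C1–C5 and C10; ring B: C5–C10; C11 on C9, C12 on C8; methyl groups on C4, C4 and C10). The same locants are used for the corresponding atoms of the monocyclic precursors.
- Step 4 is written for the enantiomer of the trans-diazaborolidine that furnishes 7; the sense of induction is checked in the first run. Reagent SMILES: BrB1N(S(=O)(=O)c2cc(cc(c2)C(F)(F)F)C(F)(F)F)C(c2ccccc2)C(c2ccccc2)N1S(=O)(=O)c1cc(cc(c1)C(F)(F)F)C(F)(F)F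
- Compounds 7–11 may be mixtures of epimers at C9 (drawn for the epimer expected from a chair transition state). This centre is erased in step 8.

**Route**

Step 1
Reactants: 1 β-cyclocitral
Product: 2 β-cyclogeraniol
Conditions: NaBH4, MeOH, 0 °C
Reagents that add atoms: none
Why: Borohydride 1,2-reduction of the hindered enal gives the primary allylic alcohol; no stereocentre is formed.

Step 2
Reactants: 2 β-cyclogeraniol; 3 itaconic anhydride
Product: 4 4-(β-cyclogeranyl) hydrogen itaconate
Conditions: toluene, 70 °C
Reagents that add atoms: none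
Why: Alcoholysis of the cyclic anhydride takes place at the carbonyl that is not conjugated to the methylidene group, so the allylic ester sits on the CH2–CO carbon (future C11) and the acrylic acid (future C12) stays free.

Step 3
Reactants: 4 4-(β-cyclogeranyl) hydrogen itaconate
Product: 5 methyl β-cyclogeranyl itaconate
Conditions: MeI, KHCO3, DMF, 20 °C
Reagents that add atoms: iodomethane, CI
Why: SN2 O-alkylation of the carboxylate under bicarbonate is mild enough to leave the itaconate double bond in place.

Step 4
Reactants: 5 methyl β-cyclogeranyl itaconate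
Product: 7 (2S)-3-(methoxycarbonyl)-2-[(1R)-1,3,3-trimethyl-2-methylidenecyclohexyl]but-3-enoic acid, via boron ketene acetal 6 (not isolated)
Conditions: trans-2-bromo-4,5-diphenyl-1,3-bis[3,5-bis(trifluoromethyl)phenylsulfonyl]-1,3,2-diazaborolidine (1.2 equiv, the enantiomer that gives 7), Et3N, CH2Cl2, −78 °C; then −20 to 20 °C; aqueous work-up
Reagents that add atoms: none
Why: Enantioselective Ireland–Claisen rearrangement: soft enolisation of the doubly activated C9 methylene gives the chiral boron ketene acetal, whose chair-like [3,3] shift forms C9–C10 and the quaternary C10 centre and moves the ring double bond to the exocyclic C5=C6 position; the diazaborolidine selects the enolate face and, through the chair, the C10 configuration, while the C9 configuration is of no consequence.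

Step 5
Reactants: 7 (2S)-3-(methoxycarbonyl)-2-[(1R)-1,3,3-trimethyl-2-methylidenecyclohexyl]but-3-enoic acid
Product: 8 1-tert-butyl 4-methyl (2S)-3-methylidene-2-[(1R)-1,3,3-trimethyl-2-methylidenecyclohexyl]butanedioate
Conditions: tert-butyl 2,2,2-trichloroacetimidate, BF3·OEt2 (cat.), CH2Cl2–cyclohexane, 20 °C
Reagents that add atoms: tert-butyl 2,2,2-trichloroacetimidate, CC(C)(C)OC(=N)C(Cl)(Cl)Cl
Why: Acid-catalysed O-tert-butylation with the imidate works at room temperature on a hindered acid, avoids heating the 1,5-diene (Cope rearrangement), and gives a C11 ester that survives the later hydride step and is removed last.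

Step 6
Reactants: 8 1-tert-butyl 4-methyl (2S)-3-methylidene-2-[(1R)-1,3,3-trimethyl-2-methylidenecyclohexyl]butanedioate
Product: 10 1-tert-butyl 4-methyl (2S)-2-[(1S,2S)-2-(hydroxymethyl)-1,3,3-trimethylcyclohexyl]-3-methylidenebutanedioate, via alkylborane 9 (not isolated)
Conditions: BH3·SMe2 (0.6 equiv), THF, 0 °C; then NaBO3·4H2O, THF–H2O, 20 °C
Reagents that add atoms: sodium perborate tetrahydrate (NaBO3·4H2O), [Na+].OO[B-](O)(O)O
Why: Hydroboration–oxidation: the electrophilic borane should add to the electron-rich 1,1-dialkyl exocyclic alkene and not to the electron-poor acrylate, with boron on the terminal C6 and hydrogen delivered to C5 from the ring face opposite the two axial methyl groups (on C10 and C4), which sets 5α-H (C6 cis to the C10 methyl group); the mild perborate oxidation spares both esters.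

Step 7
Reactants: 10 1-tert-butyl 4-methyl (2S)-2-[(1S,2S)-2-(hydroxymethyl)-1,3,3-trimethylcyclohexyl]-3-methylidenebutanedioate
Product: 11 1-tert-butyl 4-methyl (2S)-2-[(1S,2S)-2-formyl-1,3,3-trimethylcyclohexyl]-3-methylidenebutanedioate
Conditions: Dess–Martin periodinane, pyridine, CH2Cl2, 0 to 20 °C
Reagents that add atoms: none
Why: Dess–Martin oxidation gives the C6 aldehyde under buffered, non-enolising conditions, so the C5 centre is kept.

Step 8
Reactants: 11 1-tert-butyl 4-methyl (2S)-2-[(1S,2S)-2-formyl-1,3,3-trimethylcyclohexyl]-3-methylidenebutanedioate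
Product: 13 11-tert-butyl 12-methyl (5S,6S,10S)-6-hydroxydrim-8-ene-11,12-dioate, via potassium dienolate 12 (not isolated)
Conditions: KOtBu (1.1 equiv), THF, −40 to 0 °C; AcOH quench
Reagents that add atoms: none
Why: tert-Butoxide removes the C9 proton, and the ester dienolate, whose charge is delocalised through C8 onto the methylidene carbon C7, adds through C7 to the C6 aldehyde (intramolecular vinylogous aldol addition; closest known chemistry: γ-selective aldol reactions of ester dienolates and Stobbe-type condensations of succinate and itaconate esters). Ring B is closed in the 6-(enolendo)-exo-trig mode, and ring size secures the regiochemistry, because attack through C9 would give a cyclobutane and the aldehyde enolate has only a disfavoured 5-endo conjugate addition open to it. Both C9 epimers of 11 give the same planar dienolate, so the mixture converges on one C8=C9 alkene, while C5 (set in step 6) and C10 are carried through and make the ring fusion trans. The new C6 carbinol is expected to be equatorial (6α), since the carbonyl oxygen turns away from the axial C4 and C10 methyl groups in the chair-like closure, but its configuration is not needed because steps 10 and 11 reset it. The selectivity that matters is addition without dehydration to a 6,8-diene, which is why about one equivalent of base, low temperature and an acid quench hold the product as its alkoxide until work-up.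

Step 9
Reactants: 13 11-tert-butyl 12-methyl (5S,6S,10S)-6-hydroxydrim-8-ene-11,12-dioate
Product: 15 11-tert-butyl 12-methyl (5S,6S,9S,10S)-6,9-dihydroxydrim-7-ene-11,12-dioate, via dipotassium dienolate 14 (not isolated)
Conditions: KN(SiMe3)2 (2.5 equiv), THF, −78 °C; then 3-phenyl-2-(phenylsulfonyl)oxaziridine, −78 to −40 °C; aq. NH4Cl
Reagents that add atoms: 3-phenyl-2-(phenylsulfonyl)oxaziridine, O=S(=O)(N1OC1c1ccccc1)c1ccccc1
Why: γ-Deprotonation at C7 gives the dienolate of the C11 ester, which is oxygenated at its α-carbon C9 by the N-sulfonyloxaziridine (enolate hydroxylation) while the double bond moves to C7=C8 into conjugation with the C12 ester; the oxidant approaches the face opposite the axial C10 methyl group and should give the 9α-alcohol.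

Step 10
Reactants: 15 11-tert-butyl 12-methyl (5S,6S,9S,10S)-6,9-dihydroxydrim-7-ene-11,12-dioate
Product: 16 11-tert-butyl 12-methyl (5S,9S,10S)-9-hydroxy-6-oxodrim-7-ene-11,12-dioate
Conditions: Dess–Martin periodinane, pyridine, CH2Cl2, 20 °C
Reagents that add atoms: none
Why: Dess–Martin oxidation of the secondary allylic alcohol removes the C6 centre of the wrong configuration; the tertiary alcohol is inert and the buffered medium leaves C5 untouched.

Step 11
Reactants: 16 11-tert-butyl 12-methyl (5S,9S,10S)-9-hydroxy-6-oxodrim-7-ene-11,12-dioate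
Product: 17 tert-butyl (5S,6R,9S,10S)-6,9,12-trihydroxydrim-7-en-11-oate
Conditions: iBu2AlH (5 equiv), CH2Cl2, −78 °C; aq. KNaC4H4O6
Reagents that add atoms: none
Why: Aluminium hydride reduction: 1,2-addition to the enone from the α-face (the β-face is shielded by the axial C10 and C4 methyl groups) should set the axial 6β-alcohol, and the conjugated methyl ester is reduced to the primary allylic alcohol while the very hindered tert-butyl ester is expected to survive.

Step 12
Reactants: 17 tert-butyl (5S,6R,9S,10S)-6,9,12-trihydroxydrim-7-en-11-oate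
Product: 18 tert-butyl (5S,6R,9S,10S)-6,9-dihydroxy-12-oxodrim-7-en-11-oate
Conditions: (2,2,6,6-tetramethylpiperidin-1-yl)oxyl (0.1 equiv), PhI(OAc)2, CH2Cl2, 20 °C
Reagents that add atoms: none
Why: Oxoammonium-mediated oxidation is selective for the primary allylic alcohol over the hindered axial secondary and the tertiary alcohol, and stops at the enal.

Step 13
Reactants: 19 sorbaldehyde; 20 malonic acid
Product: 22 (2E,4E,6E)-octa-2,4,6-trienoic acid, via alkylidenemalonic acid 21 (not isolated)
Conditions: pyridine, piperidine (cat.), 90 °C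
Reagents that add atoms: none
Why: Knoevenagel–Doebner condensation with in-situ decarboxylation extends the dienal by two carbons to the all-E trienoic acid.

Step 14
Reactants: 18 tert-butyl (5S,6R,9S,10S)-6,9-dihydroxy-12-oxodrim-7-en-11-oate; 22 (2E,4E,6E)-octa-2,4,6-trienoic acid
Product: 24 tert-butyl (5S,6R,9S,10S)-9-hydroxy-6-[(2E,4E,6E)-octa-2,4,6-trienoyloxy]-12-oxodrim-7-en-11-oate, via mixed anhydride 23 (not isolated)
Conditions: 22, 2,4,6-trichlorobenzoyl chloride, Et3N, THF, 20 °C; then 18, DMAP, toluene, 20 to 40 °C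
Reagents that add atoms: none
Why: Yamaguchi esterification acylates the hindered axial 6β-alcohol on oxygen, so the C6 configuration is retained, and the tertiary 9-alcohol does not compete.

Step 15
Reactants: 24 tert-butyl (5S,6R,9S,10S)-9-hydroxy-6-[(2E,4E,6E)-octa-2,4,6-trienoyloxy]-12-oxodrim-7-en-11-oate
Product: 25 ustusoic acid B
Conditions: CF3CO2H–CH2Cl2 (1:4), 0 °C
Reagents that add atoms: none
Why: Acidolysis of the tert-butyl ester (loss of 2-methylpropene) frees the C11 acid without hydrolytic conditions that would endanger the trienoate, the enal or the tertiary alcohol.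

**Compound list**

1 | β-cyclocitral (2,6,6-trimethylcyclohex-1-ene-1-carbaldehyde) | CC1=C(C=O)C(C)(C)CCC1 | starting material
2 | β-cyclogeraniol [(2,6,6-trimethylcyclohex-1-en-1-yl)methanol] | CC1=C(CO)C(C)(C)CCC1 | intermediate
3 | itaconic anhydride (3-methylideneoxolane-2,5-dione) | C=C1CC(=O)OC1=O | starting material
4 | 4-(β-cyclogeranyl) hydrogen itaconate {2-methylidene-4-oxo-4-[(2,6,6-trimethylcyclohex-1-en-1-yl)methoxy]butanoic acid} | C=C(CC(=O)OCC1=C(C)CCCC1(C)C)C(=O)O | intermediate
5 | methyl β-cyclogeranyl itaconate {1-methyl 4-[(2,6,6-trimethylcyclohex-1-en-1-yl)methyl] 2-methylidenebutanedioate} | C=C(CC(=O)OCC1=C(C)CCCC1(C)C)C(=O)OC | intermediate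
6 | boron ketene acetal of 5 (C9=C11 enolate carrying the trans-4,5-diphenyl-1,3-bis[3,5-bis(trifluoromethyl)phenylsulfonyl]-1,3,2-diazaborolidin-2-yl group on oxygen; geometry not specified; the SMILES of 6 and of the reagent omit the stereocentres of the diazaborolidine) | C=C(C(=O)OC)C=C(OCC1=C(C)CCCC1(C)C)OB2N(S(=O)(=O)c3cc(cc(c3)C(F)(F)F)C(F)(F)F)C(c3ccccc3)C(c3ccccc3)N2S(=O)(=O)c2cc(cc(c2)C(F)(F)F)C(F)(F)F | intermediate
7 | (2S)-3-(methoxycarbonyl)-2-[(1R)-1,3,3-trimethyl-2-methylidenecyclohexyl]but-3-enoic acid | OC(=O)[C@H](C(=C)C(=O)OC)[C@@]1(C)CCCC(C)(C)C1=C | intermediate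
8 | 1-tert-butyl 4-methyl (2S)-3-methylidene-2-[(1R)-1,3,3-trimethyl-2-methylidenecyclohexyl]butanedioate | CC(C)(C)OC(=O)[C@H](C(=C)C(=O)OC)[C@@]1(C)CCCC(C)(C)C1=C | intermediate
9 | alkylborane from 8 (boron on C6, drawn as the monoalkylborane; 5α-H) | CC(C)(C)OC(=O)[C@H](C(=C)C(=O)OC)[C@@]1(C)CCCC(C)(C)[C@@H]1CB | intermediate
10 | 1-tert-butyl 4-methyl (2S)-2-[(1S,2S)-2-(hydroxymethyl)-1,3,3-trimethylcyclohexyl]-3-methylidenebutanedioate (CH2OH cis to the ring methyl on the neighbouring quaternary carbon) | CC(C)(C)OC(=O)[C@H](C(=C)C(=O)OC)[C@@]1(C)CCCC(C)(C)[C@@H]1CO | intermediate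
11 | 1-tert-butyl 4-methyl (2S)-2-[(1S,2S)-2-formyl-1,3,3-trimethylcyclohexyl]-3-methylidenebutanedioate (seco-aldehyde) | CC(C)(C)OC(=O)[C@H](C(=C)C(=O)OC)[C@@]1(C)CCCC(C)(C)[C@@H]1C=O | intermediate
12 | potassium dienolate of 11 (C9 deprotonated; charge on the C11 ester oxygen, C9 and C7) | [K+].[O-]C(OC(C)(C)C)=C(C(=C)C(=O)OC)[C@@]1(C)CCCC(C)(C)[C@@H]1C=O | intermediate
13 | 11-tert-butyl 12-methyl (5S,6S,10S)-6-hydroxydrim-8-ene-11,12-dioate (trans-fused; 6α-OH equatorial) | O[C@H]1CC(C(=O)OC)=C(C(=O)OC(C)(C)C)[C@@]2(C)CCCC(C)(C)[C@H]12 | intermediate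
14 | dipotassium salt of 13 (6-alkoxide and C7-deprotonated dienolate of the C11 ester) | [K+].[K+].[O-][C@H]1C=C(C(=O)OC)C(=C([O-])OC(C)(C)C)[C@@]2(C)CCCC(C)(C)[C@H]12 | intermediate
15 | 11-tert-butyl 12-methyl (5S,6S,9S,10S)-6,9-dihydroxydrim-7-ene-11,12-dioate (6α-OH, 9α-OH) | O[C@H]1C=C(C(=O)OC)[C@](O)(C(=O)OC(C)(C)C)[C@@]2(C)CCCC(C)(C)[C@H]12 | intermediate
16 | 11-tert-butyl 12-methyl (5S,9S,10S)-9-hydroxy-6-oxodrim-7-ene-11,12-dioate | O=C1C=C(C(=O)OC)[C@](O)(C(=O)OC(C)(C)C)[C@@]2(C)CCCC(C)(C)[C@H]12 | intermediate
17 | tert-butyl (5S,6R,9S,10S)-6,9,12-trihydroxydrim-7-en-11-oate (6β-OH axial, 9α-OH) | O[C@@H]1C=C(CO)[C@](O)(C(=O)OC(C)(C)C)[C@@]2(C)CCCC(C)(C)[C@H]12 | intermediate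
18 | tert-butyl (5S,6R,9S,10S)-6,9-dihydroxy-12-oxodrim-7-en-11-oate | O[C@@H]1C=C(C=O)[C@](O)(C(=O)OC(C)(C)C)[C@@]2(C)CCCC(C)(C)[C@H]12 | intermediate
19 | sorbaldehyde [(2E,4E)-hexa-2,4-dienal] | C/C=C/C=C/C=O | starting material
20 | malonic acid | OC(=O)CC(=O)O | starting material
21 | 2-[(2E,4E)-hexa-2,4-dien-1-ylidene]propanedioic acid | C/C=C/C=C/C=C(C(=O)O)C(=O)O | intermediate
22 | (2E,4E,6E)-octa-2,4,6-trienoic acid | C/C=C/C=C/C=C/C(=O)O | intermediate
23 | (2E,4E,6E)-octa-2,4,6-trienoic 2,4,6-trichlorobenzoic anhydride | C/C=C/C=C/C=C/C(=O)OC(=O)c1c(Cl)cc(Cl)cc1Cl | intermediate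
24 | tert-butyl (5S,6R,9S,10S)-9-hydroxy-6-[(2E,4E,6E)-octa-2,4,6-trienoyloxy]-12-oxodrim-7-en-11-oate | C/C=C/C=C/C=C/C(=O)O[C@@H]1C=C(C=O)[C@](O)(C(=O)OC(C)(C)C)[C@@]2(C)CCCC(C)(C)[C@H]12 | intermediate
25 | ustusoic acid B [(5S,6R,9S,10S)-9-hydroxy-6-[(2E,4E,6E)-octa-2,4,6-trienoyloxy]-12-oxodrim-7-en-11-oic acid] | C/C=C/C=C/C=C/C(=O)O[C@@H]1C=C(C=O)[C@](O)(C(=O)O)[C@@]2(C)CCCC(C)(C)[C@H]12 | target

**Step count and risks**

Total step count: 15. Longest linear sequence: 14 steps (steps 1–12, 14 and 15, from β-cyclocitral); step 13 is a one-step side branch.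

The three steps most likely to fail:

Step 4. The [3,3] shift has to bond a tetrasubstituted ring alkene carbon, so it may be slow. The chiral boron group may also discriminate the enolate faces poorly, or the chair and boat pathways may compete, which would lower the enantiomeric purity at C10. Fallback: setting out from 5, a conventional Ireland–Claisen rearrangement through the trimethylsilyl ketene acetal (LiN(iPr)2, Me3SiCl, THF, −78 to 20 °C) should give the racemic Claisen acid F1. Classical resolution by crystallisation of its salt with 1-phenylethylamine gives the diastereomeric salt F2 (the enantiomer of the amine is chosen so that the salt of 7 is the less soluble one), and acidification with dilute HCl comes back to the route at 7.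

Step 8. The aldol addition is reversible, so the ring-closed alkoxide may revert, or the aldol may lose water by elimination to a 6,8-diene. Base-induced shift of the itaconate double bond could also slow the closure. Fallback: setting out from 11, the same C6–C7 bond is made irreversibly at the ketone level. Pinnick oxidation (NaClO2, NaH2PO4, 2-methylbut-2-ene, tBuOH–H2O) gives the C6 carboxylic acid F3, and esterification (MeI, KHCO3, DMF) gives the triester F4. A vinylogous Dieckmann cyclisation (KOtBu, THF, 0 °C), driven by formation of the stabilised enolate, gives the keto diester F5. Luche reduction (NaBH4, CeCl3·7H2O, MeOH, −40 °C) from the α-face gives the 6β-alcohol F6, and the dienolate oxygenation under the conditions of step 9 gives the 6β,9α-diol F7. Reduction of its C12 methyl ester with iBu2AlH comes back to the route at 17; steps 10 and 11 are then not needed.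

Step 9. The oxidant may attack the less hindered γ-carbon C7 of the dienolate instead of the fully substituted C9, or the sulfonylimine by-product may add to the enolate. Fallback: setting out from 13, double silylation (LiN(iPr)2, 2.2 equiv, Me3SiCl, THF, −78 °C) gives the 6-O-silyl silyl ketene acetal F8. A Rubottom-type oxidation with dimethyldioxirane (acetone–CH2Cl2, −78 °C) can only attack the electron-rich C9=C11 ketene acetal bond, from the face opposite the C10 methyl group, and gives the bis(trimethylsilyl) ether F9. Desilylation with HF·pyridine comes back to the route at 15.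

**Further compounds**

F1 | step 4 | racemic 3-(methoxycarbonyl)-2-(1,3,3-trimethyl-2-methylidenecyclohexyl)but-3-enoic acid (racemate of 7, stereodescriptors omitted) | OC(=O)C(C(=C)C(=O)OC)C1(C)CCCC(C)(C)C1=C
F2 | step 4 | 1-phenylethylammonium salt of 7 (one enantiomer of the amine, whose stereocentre the SMILES omits) | [O-]C(=O)[C@H](C(=C)C(=O)OC)[C@@]1(C)CCCC(C)(C)C1=C.CC([NH3+])c1ccccc1
F3 | step 8 | (1S,2S)-2-[(2S)-1-tert-butoxy-4-methoxy-3-methylidene-1,4-dioxobutan-2-yl]-2,6,6-trimethylcyclohexane-1-carboxylic acid (C6 acid from 11) | CC(C)(C)OC(=O)[C@H](C(=C)C(=O)OC)[C@@]1(C)CCCC(C)(C)[C@@H]1C(=O)O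
F4 | step 8 | methyl ester of F3 (triester) | CC(C)(C)OC(=O)[C@H](C(=C)C(=O)OC)[C@@]1(C)CCCC(C)(C)[C@@H]1C(=O)OC
F5 | step 8 | 11-tert-butyl 12-methyl (5S,10S)-6-oxodrim-8-ene-11,12-dioate | O=C1CC(C(=O)OC)=C(C(=O)OC(C)(C)C)[C@@]2(C)CCCC(C)(C)[C@H]12
F6 | step 8 | 11-tert-butyl 12-methyl (5S,6R,10S)-6-hydroxydrim-8-ene-11,12-dioate (6β-OH, C6 epimer of 13) | O[C@@H]1CC(C(=O)OC)=C(C(=O)OC(C)(C)C)[C@@]2(C)CCCC(C)(C)[C@H]12
F7 | step 8 | 11-tert-butyl 12-methyl (5S,6R,9S,10S)-6,9-dihydroxydrim-7-ene-11,12-dioate (C6 epimer of 15) | O[C@@H]1C=C(C(=O)OC)[C@](O)(C(=O)OC(C)(C)C)[C@@]2(C)CCCC(C)(C)[C@H]12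
F8 | step 9 | 6-O-trimethylsilyl ether and trimethylsilyl ketene acetal (C11 ester, C9=C11) of the C7-deprotonated form of 13 | C[Si](C)(C)O[C@H]1C=C(C(=O)OC)C(=C(O[Si](C)(C)C)OC(C)(C)C)[C@@]2(C)CCCC(C)(C)[C@H]12
F9 | step 9 | 6,9-bis(trimethylsilyl) ether of 15 | C[Si](C)(C)O[C@H]1C=C(C(=O)OC)[C@](O[Si](C)(C)C)(C(=O)OC(C)(C)C)[C@@]2(C)CCCC(C)(C)[C@H]12
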